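**Plan**

- Retrosynthesis: the C8–prenyl bond is cut first (back to an O5 prenyl ether). The acid and the C5 hydroxyl are then tied into a 4-propyldihydrocoumarin, and the chroman O1–C2 bond is cut to a phenol and a secondary alcohol. The lactol of that dihydrocoumarin is cut at the aryl C6–benzylic bond and at its C–O bond into (E)-hex-2-enal and a symmetric 2-alkyl-5-methoxyresorcinol. Last, the aryl–CH2 bond is cut to an aryllithium and a chiral triflate.
- Enabling feature: the hexanoic acid is bound through its C3 to aromatic C6, ortho to the free C5 hydroxyl. Benzene ring A, O5 and chain atoms C1–C3 are therefore a latent six-membered lactol/lactone ring (ring C), and its benzylic carbon is the β-carbon of hex-2-enal.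
- Forward order: Evans aldol side chain, alkylation of lithiated 5-methoxyresorcinol bis-MOM ether, and deprotection to the triol. Ring C is then closed as a lactol (step 8), the chroman ring B by Mitsunobu reaction (step 10), and the lactol is oxidised to the lactone. The lactone is opened with O5-prenylation, the prenyl group is moved to C8 by para-Claisen–Cope shift, and the ester is saponified.
- Stereochemistry: chroman C3 (R) and the carbinol that becomes C2 come from the Evans syn-aldol. C2 (S) is fixed by Mitsunobu inversion. The benzylic centre (R) comes from the S-configured diphenylprolinol silyl ether in step 8.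

Key step: step 8

**Remarks on the chemistry**

- Assumption: the target is taken to be isolable as the open hydroxy acid. The last work-up therefore stops at pH 4–5 in the cold, since strong acid could close it to the dihydrocoumarin.
- The side-chain hydroxyl is carried free through step 8; the acid that removes the MOM groups also removes its TBS ether, and a secondary alcohol is a spectator in iminium catalysis.
- The lactol is carried as its methyl acetal through the Mitsunobu step and oxidised only afterwards. The ring closure thus meets a single phenol, and no oxidant meets a free phloroglucinol-type phenol.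

**Route**

Step 1
Reactants: 1 (S)-4-benzyl-3-propionyloxazolidin-2-one; 2 acetaldehyde
Product: 5 (S)-4-benzyl-3-[(2S,3R)-3-hydroxy-2-methylbutanoyl]oxazolidin-2-one, via dibutylboron Z-enolate 3 (not isolated), via dibutylboron aldolate 4 (not isolated)
Conditions: Bu2BOTf, iPr2NEt, CH2Cl2, 0 °C; 2 (excess), −78 → 0 °C; then pH 7 buffer, MeOH, 30% H2O2, 0 °C
Reagents that add atoms: none
Why: Evans syn-aldol reaction, in which the Z-boron enolate adds to acetaldehyde through a Zimmerman–Traxler chair on the enolate face remote from the benzyl group of the auxiliary, which should set both new centres as (2S,3R).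

Step 2
Reactants: 5 (S)-4-benzyl-3-[(2S,3R)-3-hydroxy-2-methylbutanoyl]oxazolidin-2-one
Product: 6 (S)-4-benzyl-3-[(2S,3R)-3-(tert-butyldimethylsilyloxy)-2-methylbutanoyl]oxazolidin-2-one
Conditions: TBSOTf, 2,6-lutidine, CH2Cl2, 0 °C
Reagents that add atoms: tert-butyldimethylsilyl trifluoromethanesulfonate, CC(C)(C)[Si](C)(C)OS(=O)(=O)C(F)(F)F
Why: Silylation of a secondary alcohol with a silyl triflate and a hindered pyridine base is fast and leaves the imide and its α-centre untouched; the TBS ether survives steps 3–6 and falls off with the MOM groups in step 7.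

Step 3
Reactants: 6 (S)-4-benzyl-3-[(2S,3R)-3-(tert-butyldimethylsilyloxy)-2-methylbutanoyl]oxazolidin-2-one
Product: 7 (2R,3R)-3-(tert-butyldimethylsilyloxy)-2-methylbutan-1-ol
Conditions: LiBH4, MeOH (1 equiv), THF, 0 °C
Reagents that add atoms: none
Why: Reductive removal of an Evans auxiliary, in which LiBH4 reduces the exocyclic imide carbonyl to the primary alcohol without epimerising the α-methyl centre and releases the oxazolidinone for recovery.

Step 4
Reactants: 7 (2R,3R)-3-(tert-butyldimethylsilyloxy)-2-methylbutan-1-ol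
Product: 8 (2R,3R)-3-(tert-butyldimethylsilyloxy)-2-methylbutyl trifluoromethanesulfonate
Conditions: Tf2O, 2,6-lutidine, CH2Cl2, −78 °C; short cold work-up, used at once
Reagents that add atoms: trifluoromethanesulfonic anhydride, O=S(=O)(OS(=O)(=O)C(F)(F)F)C(F)(F)F
Why: O-Sulfonylation of a primary alcohol at low temperature gives a leaving group good enough for SN2 displacement at a β-branched carbon, and no stereocentre takes part.

Step 5
Reactants: 9 5-methoxyresorcinol
Product: 10 1-methoxy-3,5-bis(methoxymethoxy)benzene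
Conditions: MOMCl, iPr2NEt, CH2Cl2, 0 °C → rt
Reagents that add atoms: chloromethyl methyl ether, COCCl
Why: Williamson-type O-alkylation of both phenols with MOMCl masks the acidic hydroxyls and installs the directing groups for the metalation that follows.

Step 6
Reactants: 10 1-methoxy-3,5-bis(methoxymethoxy)benzene; 8 (2R,3R)-3-(tert-butyldimethylsilyloxy)-2-methylbutyl trifluoromethanesulfonate
Product: 12 tert-butyl{[(2R,3R)-4-[4-methoxy-2,6-bis(methoxymethoxy)phenyl]-3-methylbutan-2-yl]oxy}dimethylsilane, via aryllithium 11 (not isolated)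
Conditions: n-BuLi (1.2 equiv), THF, 0 °C; then 8, −78 → 0 °C
Reagents that add atoms: none
Why: Directed ortho-metalation followed by SN2 alkylation, in which n-BuLi removes the proton between the two chelating OMOM groups in preference to those next to the weaker OMe director and the aryllithium displaces the primary triflate without touching a stereocentre.

Step 7
Reactants: 12 tert-butyl{[(2R,3R)-4-[4-methoxy-2,6-bis(methoxymethoxy)phenyl]-3-methylbutan-2-yl]oxy}dimethylsilane
Product: 13 2-[(2R,3R)-3-hydroxy-2-methylbutyl]-5-methoxybenzene-1,3-diol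
Conditions: conc. HCl (cat.), MeOH, 40 °C, argon
Reagents that add atoms: none
Why: Acid-catalysed methanolysis cleaves the two aryl MOM acetals and the secondary TBS ether in one operation and releases the symmetric resorcinol, whose two open ring carbons are equivalent.

Step 8
Reactants: 13 2-[(2R,3R)-3-hydroxy-2-methylbutyl]-5-methoxybenzene-1,3-diol; 14 (E)-hex-2-enal
Product: 16 (4R)-8-[(2R,3R)-3-hydroxy-2-methylbutyl]-5-methoxy-4-propylchromane-2,7-diol (C2 anomers), via hydroxy aldehyde 15 (not isolated)
Conditions: (S)-2-[diphenyl(trimethylsilyloxy)methyl]pyrrolidine (20 mol%), PhCO2H (20 mol%), 13 (1.3 equiv), 14 (1.0 equiv), CH2Cl2, 0 °C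
Reagents that add atoms: none
Why: Iminium catalysis, in which the secondary amine condenses with 14 to an E-configured unsaturated iminium ion, a free ring carbon of 13 (ortho to one hydroxyl, para to the other) attacks its β-carbon in a Friedel–Crafts-type conjugate addition, and rearomatisation with hydrolysis of the enamine releases aldehyde 15 and the catalyst. The closest known reaction type is the diarylprolinol silyl ether catalysed Friedel–Crafts alkylation–hemiacetalisation of electron-rich phenols and naphthols with enals, which gives 4-substituted chroman-2-ols. The lactol ring closes by 6-exo-trig addition of the flanking phenolic hydroxyl to the aldehyde carbonyl, which marks this oxygen as the future O5 and leaves the other as the only phenol. The new benzylic centre is controlled by the catalyst alone: the diphenyl(trimethylsilyloxy)methyl group of the S-configured pyrrolidine blocks one face of the s-trans iminium ion, so the arene should add to the Re face of the β-carbon and give 4R, the remote side-chain centres having no say. The step needs C- over O-alkylation and mono- over bis-annulation; the first follows from the phloroglucinol-like nucleophilicity of the ring carbons and the reversibility of phenol oxa-Michael addition, the second from the excess of 13, the single equivalent of enal and the weaker donor strength of the acetal oxygen in 16, while regiochemistry is no issue because the two open ring carbons of 13 are homotopic.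

Step 9
Reactants: 16 (4R)-8-[(2R,3R)-3-hydroxy-2-methylbutyl]-5-methoxy-4-propylchromane-2,7-diol
Product: 17 (4R)-8-[(2R,3R)-3-hydroxy-2-methylbutyl]-2,5-dimethoxy-4-propylchroman-7-ol (C2 anomers)
Conditions: MeOH (10 equiv), pyridinium p-toluenesulfonate (cat.), 4 Å MS, CH2Cl2, rt
Reagents that add atoms: methanol, CO
Why: Acid-catalysed acetal exchange of a chroman-2-ol through its oxocarbenium ion (Fischer-type glycosidation) masks the aldehyde oxidation level as a neutral mixed acetal, and the limited amount of methanol keeps the ring-closed acetal favoured over the open dimethyl acetal.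

Step 10
Reactants: 17 (4R)-8-[(2R,3R)-3-hydroxy-2-methylbutyl]-2,5-dimethoxy-4-propylchroman-7-ol
Product: 19 (4R,8S,9R)-2,5-dimethoxy-8,9-dimethyl-4-propyl-3,4,9,10-tetrahydro-2H,8H-pyrano[2,3-f]chromene (C2 anomers), via alkoxyphosphonium phenoxide 18 (not isolated)
Conditions: PPh3, DIAD, THF, 0 °C → rt
Reagents that add atoms: none
Why: Intramolecular Mitsunobu etherification, in which the secondary alcohol is activated as its alkoxyphosphonium ion and displaced by the only phenoxide in a 6-exo-tet SN2 closure with inversion, turning the R carbinol into the S-configured O–CH(CH3) centre of a trans-2,3-dimethylchroman.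

Step 11
Reactants: 19 (4R,8S,9R)-2,5-dimethoxy-8,9-dimethyl-4-propyl-3,4,9,10-tetrahydro-2H,8H-pyrano[2,3-f]chromene
Product: 21 (4R,8S,9R)-5-methoxy-8,9-dimethyl-4-propyl-3,4,9,10-tetrahydro-2H,8H-pyrano[2,3-f]chromen-2-one, via tricyclic lactol 20 (not isolated)
Conditions: CrO3, H2SO4, H2O, acetone, 0 °C; i-PrOH quench
Reagents that add atoms: water, O
Why: Jones oxidation, in which the aqueous acid hydrolyses the methyl acetal to lactol 20 and hexavalent chromium oxidises it to the lactone; no free phenol is left and the benzylic centre, being β to the carbonyl, cannot epimerise.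

Step 12
Reactants: 21 (4R,8S,9R)-5-methoxy-8,9-dimethyl-4-propyl-3,4,9,10-tetrahydro-2H,8H-pyrano[2,3-f]chromen-2-one; 22 prenyl bromide (1-bromo-3-methylbut-2-ene)
Product: 24 methyl (3R)-3-[(2S,3R)-7-methoxy-2,3-dimethyl-5-(3-methylbut-2-enyloxy)chroman-6-yl]hexanoate, via sodium phenoxide 23 (not isolated)
Conditions: NaOMe (1.1 equiv), MeOH, 0 °C → rt; evaporate; 22, DMF, 0 °C → rt
Reagents that add atoms: sodium methoxide, [Na+].[O-]C
Why: Transesterification of the aryl ester by methoxide opens the dihydrocoumarin to the methyl ester and the phenoxide, which is O-alkylated by the allylic bromide in a Williamson ether synthesis.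

Step 13
Reactants: 24 methyl (3R)-3-[(2S,3R)-7-methoxy-2,3-dimethyl-5-(3-methylbut-2-enyloxy)chroman-6-yl]hexanoate
Product: 27 methyl (3R)-3-[(2S,3R)-5-hydroxy-7-methoxy-2,3-dimethyl-8-(3-methylbut-2-enyl)chroman-6-yl]hexanoate, via ortho-dienone 25 (not isolated), via para-dienone 26 (not isolated)
Conditions: PhNEt2, 190 °C, sealed tube, argon
Reagents that add atoms: none
Why: Aromatic para-Claisen rearrangement, in which the [3,3] shift to a substituted ortho carbon gives dienone 25 that cannot enolise and passes the allyl unit on by a Cope [3,3] shift to the only free ring carbon, para to the oxygen, where the second allylic inversion restores the 3-methylbut-2-enyl group and 26 tautomerises to the phenol.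

Step 14
Reactants: 27 methyl (3R)-3-[(2S,3R)-5-hydroxy-7-methoxy-2,3-dimethyl-8-(3-methylbut-2-enyl)chroman-6-yl]hexanoate
Product: 29 (3R)-3-[(2S,3R)-5-hydroxy-7-methoxy-2,3-dimethyl-8-(3-methylbut-2-enyl)chroman-6-yl]hexanoic acid, via lithium carboxylate 28 (not isolated)
Conditions: LiOH, THF/MeOH/H2O, rt; then cold dilute HCl to pH 4–5
Reagents that add atoms: lithium hydroxide, [Li+].[OH-]
Why: Saponification of an unhindered methyl ester with LiOH touches no enolisable stereocentre, and mild acidification should release the hydroxy acid without closing it to the lactone.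

**Compound list**

1 | (S)-4-benzyl-3-propionyloxazolidin-2-one | CCC(=O)N1[C@@H](Cc2ccccc2)COC1=O | starting material
2 | acetaldehyde | CC=O | starting material
3 | dibutylboron Z-enolate of 1 (formed in situ) | C/C=C(\OB(CCCC)CCCC)N1[C@@H](Cc2ccccc2)COC1=O | intermediate
4 | dibutylboron aldolate of 5 (formed in situ) | C[C@@H](OB(CCCC)CCCC)[C@H](C)C(=O)N1[C@@H](Cc2ccccc2)COC1=O | intermediate
5 | (S)-4-benzyl-3-[(2S,3R)-3-hydroxy-2-methylbutanoyl]oxazolidin-2-one | C[C@@H](O)[C@H](C)C(=O)N1[C@@H](Cc2ccccc2)COC1=O | intermediate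
6 | (S)-4-benzyl-3-[(2S,3R)-3-(tert-butyldimethylsilyloxy)-2-methylbutanoyl]oxazolidin-2-one | C[C@@H](O[Si](C)(C)C(C)(C)C)[C@H](C)C(=O)N1[C@@H](Cc2ccccc2)COC1=O | intermediate
7 | (2R,3R)-3-(tert-butyldimethylsilyloxy)-2-methylbutan-1-ol | C[C@@H](O[Si](C)(C)C(C)(C)C)[C@H](C)CO | intermediate
8 | (2R,3R)-3-(tert-butyldimethylsilyloxy)-2-methylbutyl trifluoromethanesulfonate | C[C@@H](O[Si](C)(C)C(C)(C)C)[C@H](C)COS(=O)(=O)C(F)(F)F | intermediate
9 | 5-methoxyresorcinol | COc1cc(O)cc(O)c1 | starting material
10 | 1-methoxy-3,5-bis(methoxymethoxy)benzene | COCOc1cc(OC)cc(OCOC)c1 | intermediate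
11 | [4-methoxy-2,6-bis(methoxymethoxy)phenyl]lithium (formed in situ) | [Li]c1c(OCOC)cc(OC)cc1OCOC | intermediate
12 | tert-butyl{[(2R,3R)-4-[4-methoxy-2,6-bis(methoxymethoxy)phenyl]-3-methylbutan-2-yl]oxy}dimethylsilane | COCOc1cc(OC)cc(OCOC)c1C[C@@H](C)[C@@H](C)O[Si](C)(C)C(C)(C)C | intermediate
13 | 2-[(2R,3R)-3-hydroxy-2-methylbutyl]-5-methoxybenzene-1,3-diol | COc1cc(O)c(C[C@@H](C)[C@@H](C)O)c(O)c1 | intermediate
14 | (E)-hex-2-enal | CCC/C=C/C=O | starting material
15 | (3R)-3-{2,4-dihydroxy-3-[(2R,3R)-3-hydroxy-2-methylbutyl]-6-methoxyphenyl}hexanal (formed in situ) | CCC[C@H](CC=O)c1c(O)c(C[C@@H](C)[C@@H](C)O)c(O)cc1OC | intermediate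
16 | (4R)-8-[(2R,3R)-3-hydroxy-2-methylbutyl]-5-methoxy-4-propylchromane-2,7-diol (C2 anomers) | OC1C[C@@H](CCC)c2c(O1)c(C[C@@H](C)[C@@H](C)O)c(O)cc2OC | intermediate
17 | (4R)-8-[(2R,3R)-3-hydroxy-2-methylbutyl]-2,5-dimethoxy-4-propylchroman-7-ol (C2 anomers) | COC1C[C@@H](CCC)c2c(O1)c(C[C@@H](C)[C@@H](C)O)c(O)cc2OC | intermediate
18 | {(2R,3R)-4-[(4R)-2,5-dimethoxy-7-oxido-4-propylchroman-8-yl]-3-methylbutan-2-yl}oxy(triphenyl)phosphonium, zwitterion (formed in situ) | COC1C[C@@H](CCC)c2c(O1)c(C[C@@H](C)[C@@H](C)O[P+](c3ccccc3)(c3ccccc3)c3ccccc3)c([O-])cc2OC | intermediate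
19 | (4R,8S,9R)-2,5-dimethoxy-8,9-dimethyl-4-propyl-3,4,9,10-tetrahydro-2H,8H-pyrano[2,3-f]chromene (C2 anomers) | COC1C[C@@H](CCC)c2c(OC)cc3O[C@@H](C)[C@H](C)Cc3c2O1 | intermediate
20 | (4R,8S,9R)-5-methoxy-8,9-dimethyl-4-propyl-3,4,9,10-tetrahydro-2H,8H-pyrano[2,3-f]chromen-2-ol (formed in situ) | OC1C[C@@H](CCC)c2c(OC)cc3O[C@@H](C)[C@H](C)Cc3c2O1 | intermediate
21 | (4R,8S,9R)-5-methoxy-8,9-dimethyl-4-propyl-3,4,9,10-tetrahydro-2H,8H-pyrano[2,3-f]chromen-2-one | O=C1C[C@@H](CCC)c2c(OC)cc3O[C@@H](C)[C@H](C)Cc3c2O1 | intermediate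
22 | prenyl bromide (1-bromo-3-methylbut-2-ene) | CC(C)=CCBr | starting material
23 | sodium (2S,3R)-7-methoxy-6-[(3R)-1-methoxy-1-oxohexan-3-yl]-2,3-dimethylchroman-5-olate (formed in situ) | CCC[C@H](CC(=O)OC)c1c([O-])c2c(cc1OC)O[C@@H](C)[C@H](C)C2.[Na+] | intermediate
24 | methyl (3R)-3-[(2S,3R)-7-methoxy-2,3-dimethyl-5-(3-methylbut-2-enyloxy)chroman-6-yl]hexanoate | CCC[C@H](CC(=O)OC)c1c(OCC=C(C)C)c2c(cc1OC)O[C@@H](C)[C@H](C)C2 | intermediate
25 | methyl (3R)-3-[(2S,3R)-7-methoxy-2,3-dimethyl-6-(2-methylbut-3-en-2-yl)-5-oxo-3,4,5,6-tetrahydro-2H-chromen-6-yl]hexanoate (C6 epimers, formed in situ) | CCC[C@H](CC(=O)OC)C1(C(C)(C)C=C)C(=O)C2=C(C=C1OC)O[C@@H](C)[C@H](C)C2 | intermediate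
26 | methyl (3R)-3-[(2S,3R)-7-methoxy-2,3-dimethyl-8-(3-methylbut-2-enyl)-5-oxo-3,4,5,8-tetrahydro-2H-chromen-6-yl]hexanoate (C8 epimers, formed in situ) | CCC[C@H](CC(=O)OC)C1=C(OC)C(CC=C(C)C)C2=C(C[C@@H](C)[C@H](C)O2)C1=O | intermediate
27 | methyl (3R)-3-[(2S,3R)-5-hydroxy-7-methoxy-2,3-dimethyl-8-(3-methylbut-2-enyl)chroman-6-yl]hexanoate | CCC[C@H](CC(=O)OC)c1c(O)c2c(c(CC=C(C)C)c1OC)O[C@@H](C)[C@H](C)C2 | intermediate
28 | lithium (3R)-3-[(2S,3R)-5-hydroxy-7-methoxy-2,3-dimethyl-8-(3-methylbut-2-enyl)chroman-6-yl]hexanoate (formed in situ) | CCC[C@H](CC(=O)[O-])c1c(O)c2c(c(CC=C(C)C)c1OC)O[C@@H](C)[C@H](C)C2.[Li+] | intermediate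
29 | (3R)-3-[(2S,3R)-5-hydroxy-7-methoxy-2,3-dimethyl-8-(3-methylbut-2-enyl)chroman-6-yl]hexanoic acid | CCC[C@H](CC(=O)O)c1c(O)c2c(c(CC=C(C)C)c1OC)O[C@@H](C)[C@H](C)C2 | target

**Step count**

Total: 14 steps. Longest linear sequence: 13 steps (steps 1–4, then 6–14); step 5 is a one-step branch.

**Steps most likely to fail**

Step 8. What may go wrong: a second annulation at the remaining ring carbon when conversion is pushed; erosion of enantioselectivity by an acid-promoted background addition of the very nucleophilic ring to the free enal; and stalling of turnover when the catalyst is held as an aminal of the lactol. The fallback sets out from 13 and comes back at 21. Pechmann condensation of 13 with ethyl 3-oxohexanoate in CF3CO2H at rt should give 7-hydroxy-8-[(2R,3R)-3-hydroxy-2-methylbutyl]-5-methoxy-4-propyl-2H-chromen-2-one F1; the symmetric resorcinol can give only this coumarin. Asymmetric conjugate reduction follows, with Cu(OAc)2, DTBM-SEGPHOS (the enantiomer that gives 4R, to be fixed on a model 4-alkylcoumarin), diethoxymethylsilane and t-BuOH in toluene, and a fluoride work-up to free the transiently silylated hydroxyls. It should give (4R)-7-hydroxy-8-[(2R,3R)-3-hydroxy-2-methylbutyl]-5-methoxy-4-propylchroman-2-one F2. Mitsunobu closure of F2 (PPh3, DIAD, THF) as in step 10 then leads directly to lactone 21, and steps 9 and 11 are not needed.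

Step 6. What may go wrong: slow SN2 displacement at the β-branched carbon by a doubly ortho-substituted aryllithium, so that decomposition of the triflate (elimination, alkylation of THF) or proton transfer takes over; and partial metalation next to the methoxy group. The fallback sets out from 10 and 7 and comes back at 12, replacing the SN2 step by an sp2–sp3 Negishi coupling. Quenching 11 with I2 should give 2-iodo-5-methoxy-1,3-bis(methoxymethoxy)benzene F3. Alcohol 7 with I2, PPh3 and imidazole in CH2Cl2 should give tert-butyl{[(2R,3S)-4-iodo-3-methylbutan-2-yl]oxy}dimethylsilane F4. Zinc dust and LiCl in THF convert F4 into {(2S,3R)-3-[tert-butyl(dimethyl)silyloxy]-2-methylbutyl}zinc iodide F5. Coupling of F3 with F5 under Pd(OAc)2 and 2-dicyclohexylphosphino-2',6'-dimethoxybiphenyl in THF at 50 °C should then give 12.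

Step 13. What may go wrong: ionisation of the allyl aryl ether or fragmentation of dienone 25 with loss of the five-carbon unit, an incomplete Cope shift, and thermal degradation. Closure of 27 to its lactone in the hot medium would do no harm, since step 14 opens it again. The fallback sets out from 21 and comes back at 29. Bromination of the single free ring carbon of 21 with N-bromosuccinimide in MeCN at 0 °C should give (4R,8S,9R)-6-bromo-5-methoxy-8,9-dimethyl-4-propyl-3,4,9,10-tetrahydro-2H,8H-pyrano[2,3-f]chromen-2-one F6. Linear-selective Negishi coupling with prenylzinc bromide, Pd(OAc)2 and 2-dicyclohexylphosphino-2',6'-bis(dimethylamino)biphenyl in THF should give (4R,8S,9R)-5-methoxy-8,9-dimethyl-6-(3-methylbut-2-enyl)-4-propyl-3,4,9,10-tetrahydro-2H,8H-pyrano[2,3-f]chromen-2-one F7. LiOH under the conditions of step 14 opens the lactone of F7 to 29.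

**Further compounds**

F1 | step 8 | 7-hydroxy-8-[(2R,3R)-3-hydroxy-2-methylbutyl]-5-methoxy-4-propyl-2H-chromen-2-one | O=C1C=C(CCC)c2c(O1)c(C[C@@H](C)[C@@H](C)O)c(O)cc2OC
F2 | step 8 | (4R)-7-hydroxy-8-[(2R,3R)-3-hydroxy-2-methylbutyl]-5-methoxy-4-propylchroman-2-one | O=C1C[C@@H](CCC)c2c(O1)c(C[C@@H](C)[C@@H](C)O)c(O)cc2OC
F3 | step 6 | 2-iodo-5-methoxy-1,3-bis(methoxymethoxy)benzene | COCOc1cc(OC)cc(OCOC)c1I
F4 | step 6 | tert-butyl{[(2R,3S)-4-iodo-3-methylbutan-2-yl]oxy}dimethylsilane | C[C@@H](O[Si](C)(C)C(C)(C)C)[C@H](C)CI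
F5 | step 6 | {(2S,3R)-3-[tert-butyl(dimethyl)silyloxy]-2-methylbutyl}zinc iodide | C[C@@H](O[Si](C)(C)C(C)(C)C)[C@H](C)C[Zn]I
F6 | step 13 | (4R,8S,9R)-6-bromo-5-methoxy-8,9-dimethyl-4-propyl-3,4,9,10-tetrahydro-2H,8H-pyrano[2,3-f]chromen-2-one | O=C1C[C@@H](CCC)c2c(OC)c(Br)c3O[C@@H](C)[C@H](C)Cc3c2O1
F7 | step 13 | (4R,8S,9R)-5-methoxy-8,9-dimethyl-6-(3-methylbut-2-enyl)-4-propyl-3,4,9,10-tetrahydro-2H,8H-pyrano[2,3-f]chromen-2-one | O=C1C[C@@H](CCC)c2c(OC)c(CC=C(C)C)c3O[C@@H](C)[C@H](C)Cc3c2O1
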